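## Analysis of the target

Compound 21 is a cyclohexane with no ring other than the two benzene rings of its acyl groups. It is the quinic acid core, esterified at O3 with (E)-caffeic acid and at O4 with (E)-p-coumaric acid. The ring is numbered C1 (quaternary, OH and CO2H), C2 (CH2), C3 (caffeate), C4 (p-coumarate), C5 (free OH), C6 (CH2). The SMILES puts O1, O3 and O4 on one face and O5 with the carboxyl on the other, which is the natural (−)-quinic acid series, (1R,3R,4S,5R) for this diester. Three stereocentres are contiguous (C3/C4 cis, C4/C5 trans); the fourth, C1, is fully substituted and related only 1,3 to C3 and C5. The sensitive points are the two different cinnamates on neighbouring cis oxygens beside a free hydroxyl (acyl migration and ester loss in base), the catechol and phenol (oxidation), the E-alkenes (no hydrogenation once they are attached) and the tertiary α-hydroxy acid. The carbocycle is simple; the difficulty is to tell five oxygen functions apart on one small ring and to control a quaternary carbinol that has no neighbouring stereocentre. The plan rests on one feature: O4 is trans to O5, O5 is cis to the C1 carboxyl, and O3 is cis to O4. A C4=C5 double bond in a cyclohexene that already carries C1 and C3 can therefore be epoxidized on the O1/O3 face and opened at C5 by the carboxyl across the ring. This sets C4 and C5 and ties O5 and the carboxyl into a 1,5-lactone, and the same C4=C5 bond is the natural site for a ring-closing olefin metathesis.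

## Retrosynthetic reasoning

21 back to 20. The last bonds to be broken are the O5–C7 lactone bond and the three aryl acetate bonds. Keeping O5 and the carboxyl tied together until the end means neither interferes with the acylations, and no separate carboxyl protecting group has to be removed beside two cinnamates. The forward step must hydrolyse a strained γ-lactone and three aryl esters in aqueous acid while two alkyl cinnamates stay in place.

20 back to 16 and 19, and 16 back to 12 and 15. The ester C–O bonds at O4 and then O3 are cut. In the bicyclic lactone 12, O3 is equatorial and open, O4 is axial under the lactone bridge, and O1 is tertiary. The first acid chloride (15) should therefore go to O3 and the second (19) to O4, so the two different acyl groups are placed by the shape of 12 without protecting groups. The acid chlorides come from 13 and 17 through the acetates 14 and 18; the phenols are masked as acetates so that they fall in the final acid step.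

12 back to 11, 10 and 9. Cutting the C5–O lactone bond, with inversion at C5, leads to the epoxy acid 11 and its ester 10, with the oxirane on the O1/O3 face and the carboxyl on the other. Cutting both oxirane C–O bonds leads to cyclohexene 9. C4 and C5 are then set by two substrate-controlled events: delivery of a peracid by the allylic and homoallylic hydroxyls, and an intramolecular trans-diaxial opening. Every oxygen introduced is kept.

9 back to 8. The C4=C5 bond is cut by ring-closing metathesis. This is the only ring bond whose cleavage leaves both existing stereocentres (C1 and C3) in an open chain and requires no new stereocentre at ring closure. The alkene is needed in any case for the next step. The forward reaction has to close a six-membered ring from a 1,7-diene with a free allylic and a free tertiary alcohol.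

8 back to 7, and 7 back to 3 and 5. The C3–H bond is cut (1,3-syn reduction of a β-hydroxy ketone through a boron chelate), then the C1–C2 bond (aldol addition of the enolsilane 5 to the ketone carbonyl of keto ester 3 under a chiral copper Lewis acid). The quaternary C1 is thereby made catalytically and enantioselectively, and C3 is relayed from it.

3 back to 1 and 2, and 5 back to 4. One acyl C–C bond is made by single addition of the allyl Grignard 2 to the oxalate 1. The silyloxydiene 5 is the enol silane of 4.

## Alternatives that were turned down

Alternative 1: The tertiary C1–O bond is made by epoxidizing the C1=C2 double bond of an ester of shikimic acid A2; the extra C2–O bond is removed afterwards. The forward key step is a hydroxyl-directed peracid epoxidation of the 5-O-silyl methyl ester of A2 to the epoxide A1, with the oxirane cis to O3.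
- For: C3, C4 and C5 come from the chiral pool with the right configuration, and O5 arrives already set apart as a silyl ether. On stereochemical economy, and probably on step count to a differentiated core, this alternative is stronger than the chosen route.
- Against: the alkene is conjugated to the ester and therefore a poor partner for an electrophilic peracid. The oxirane of A1 must then be opened reductively at C2 with the C1–O bond kept, whereas electron-transfer reductants cleave the α C–O bond of an α,β-epoxy ester; a halide opening and radical reduction detour is needed. The carboxyl is a simple alkyl ester that would have to be cleaved beside two cinnamates at the end. Selective silylation of O5 needs an acetonide put on and taken off.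
- In its place the chosen route offers oxidation of an isolated, electron-rich alkene, no C–O bond that is made only to be broken, a carboxyl mask (the lactone of 12) that opens in acid beside cinnamates, and independence from the cyclitol pool: either enantiomer and ring-modified analogues follow from the ligand and from 1, 2 and 4.

Alternative 2: The C5–C6 bond is made by intramolecular addition of a 2-substituted allylsilane to a C5 aldehyde in a chain derived from 2-deoxy-L-ribose A4. The forward key step is a Lewis-acid-promoted cyclization to the methylenecyclohexanol A3, with an exocyclic C1=C7 alkene, O3/O4 as an acetonide and O5 trans to O4.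
- For: C3 and C4 come from the sugar, the ring closure creates C5, and the exocyclic alkene is a handle for C1.
- Against: the sugar is the unnatural enantiomer. The C5 configuration depends on the facial preference of an α,β-dialkoxy aldehyde under a Lewis acid that also threatens the acetonide. C1 still needs both an OH and a carboxyl, and its face is not controlled by any nearby element, because the oxygens at C3 and C5 lie 1,3 to it on opposite faces. The acetonide ties together O3 and O4, which must carry different acyl groups, and leaves free O5, which must stay free, so the protecting pattern has to be inverted.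
- Compared with the chosen route it is longer and has two stereocentres (C5 and C1) under uncertain control; in the chosen route each of the four has a defined controlling element.

Alternative 3: The C1–C6 and C2–C3 bonds are made by a Diels–Alder reaction of buta-1,3-diene A7 with the lactate-derived chiral dienophile A6, 2-tert-butyl-5-methylene-1,3-dioxolan-4-one. The forward key step gives the spiro cyclohexene A5, with C1 set by addition anti to the tert-butyl group.
- For: C1 is set by a stoichiometric auxiliary with a well-understood facial bias, the α-hydroxy acid arrives protected, and A5 already has the C4=C5 alkene. On robustness of the individual steps and on control of C1 it is at least as strong as the chosen route.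
- Against: A5 has no oxygen at C3. After auxiliary removal it has to be brought in by halolactonization at C4=C5, elimination to C3=C4 and cis-dihydroxylation before the route reaches 12. That is four operations after ring formation, with a halogen put in and taken out and an osmium-mediated oxidation. A6 itself takes three steps, and A7 is a gas that needs a sealed vessel.
- In its place the chosen route offers catalytic asymmetric induction, a C3 oxygen already present at ring closure so that the alkene is used only once, and about one step fewer to 12.

Key step: step 5

Assumption: the copper–bis(oxazoline) aldol of 3 is taken to follow the facial sense known for pyruvate esters (the (S,S) ligand exposing the si face of the ketone), so the (R,R) ligand is specified for the 2R adduct.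

## Route

Step 1
Reactants: 1 diethyl oxalate; 2 allylmagnesium bromide
Product: 3 ethyl 2-oxopent-4-enoate
Conditions: 2 (1.0 equiv) added to 1 (1.5 equiv), THF/Et2O, −78 °C; 1 M HCl quench at −78 °C; distillation
Reagents that add atoms: none
Why: Single acyl substitution of an oxalate diester by a Grignard reagent; the magnesium hemiketal alkoxide is stable at −78 °C and collapses only on the acidic quench, so a second addition is avoided, and the cold acidic work-up limits migration of the terminal alkene into conjugation.

Step 2
Reactants: 4 methyl vinyl ketone
Product: 5 2-(trimethylsilyloxy)buta-1,3-diene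
Conditions: Me3SiCl, Et3N, DMF, 80 °C; distillation
Reagents that add atoms: chlorotrimethylsilane, C[Si](C)(C)Cl
Why: Silyl enol ether formation at the only enolizable position of the enone (the methyl group), a standard preparation of this diene.

Step 3
Reactants: 3 ethyl 2-oxopent-4-enoate; 5 2-(trimethylsilyloxy)buta-1,3-diene
Product: 7 ethyl (2R)-2-hydroxy-4-oxo-2-(prop-2-en-1-yl)hex-5-enoate, via silyl ether 6 (not isolated)
Conditions: Cu(OTf)2 (10 mol %), (R,R)-tBu-box [2,2'-(propane-2,2-diyl)bis((4R)-4-tert-butyl-4,5-dihydrooxazole)] (11 mol %), THF, −78 → −40 °C; then 1 M HCl, THF, 0 °C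
Reagents that add atoms: none
Why: Catalytic enantioselective Mukaiyama aldol addition of a ketone enolsilane to an α-keto ester: 3 chelates the divalent copper centre through both carbonyl oxygens, a tert-butyl group of the ligand covers one face of the ketone, and the CH2 terminus of the enolsilane in 5 adds to the open re face, setting C2 as R. Silyl transfer gives 6, and brief dilute acid frees the tertiary alcohol without disturbing the vinyl ketone.

Step 4
Reactants: 7 ethyl (2R)-2-hydroxy-4-oxo-2-(prop-2-en-1-yl)hex-5-enoate
Product: 8 ethyl (2R,4R)-2,4-dihydroxy-2-(prop-2-en-1-yl)hex-5-enoate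
Conditions: Et2BOMe (1.1 equiv), THF/MeOH 4:1, −78 °C; NaBH4 (1.1 equiv), −78 °C; AcOH quench, MeOH co-evaporation; chromatography on Et3N-washed silica, used at once
Reagents that add atoms: none
Why: Narasaka–Prasad 1,3-syn reduction: boron bridges the tertiary alkoxide and the ketone in a half-chair in which the allyl group should sit pseudo-equatorial and the smaller, flat ester pseudo-axial, and external hydride adds axially at C4, placing vinyl cis to allyl on the chelate ring (4R, the 2,4-syn diol). Carbonyl activation by boron at −78 °C should favour 1,2- over 1,4-reduction, and neutral handling keeps the γ-hydroxy ester from lactonizing.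

Step 5
Reactants: 8 ethyl (2R,4R)-2,4-dihydroxy-2-(prop-2-en-1-yl)hex-5-enoate
Product: 9 ethyl (1R,3R)-1,3-dihydroxycyclohex-4-ene-1-carboxylate
Conditions: second-generation Grubbs catalyst (H2IMes)(PCy3)Cl2Ru=CHPh (3 mol %), 1,4-benzoquinone (10 mol %), CH2Cl2 (0.01 M), 40 °C
Reagents that add atoms: none
Why: Ring-closing olefin metathesis of a 1,7-diene; the closest known class is dienes carrying a free allylic and a free tertiary alcohol. The ruthenium benzylidene exchanges first onto the unhindered allyl terminus, the new alkylidene adds to the vinyl group of the carbinol in a [2+2] step, and cycloreversion of the ruthenacyclobutane releases the cyclohexene and Ru=CH2, which carries the chain with loss of ethylene. The one ring closes as a six-membered carbocycle by intramolecular alkylidene–alkene [2+2]/retro-[2+2], with the new C4=C5 bond endocyclic and necessarily cis. No stereocentre is formed; C1 and C3 come from steps 3 and 4 and are not touched. The step needs cyclization to outrun acyclic diene oligomerization, and it must avoid hydride-mediated alkene migration and redox isomerization of the allylic alcohol to a ketone. The fully substituted C1 (gem-disubstituent effect), the strain-free ring size, high dilution and escape of ethylene secure the first. A short reaction time at 40 °C with benzoquinone as hydride scavenger secures the second. The free allylic hydroxyl is known to speed alkylidene transfer with this catalyst class.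

Step 6
Reactants: 9 ethyl (1R,3R)-1,3-dihydroxycyclohex-4-ene-1-carboxylate
Product: 10 ethyl (1S,3R,4R,5S)-4,5-epoxy-1,3-dihydroxycyclohexane-1-carboxylate (oxirane cis to both hydroxyls)
Conditions: mCPBA (1.2 equiv), NaHCO3, CH2Cl2, 0 °C
Reagents that add atoms: 3-chloroperoxybenzoic acid, O=C(OO)c1cccc(Cl)c1
Why: Henbest hydroxyl-directed epoxidation: the peracid is hydrogen-bonded to the allylic 3-OH and the homoallylic 1-OH, both on the same face, and the ester on the other face adds steric bias, so oxygen is delivered to C4=C5 cis to O3. This sets C4 and C5 of the oxirane; the bicarbonate buffer keeps the product from acid opening.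

Step 7
Reactants: 10 ethyl (1S,3R,4R,5S)-4,5-epoxy-1,3-dihydroxycyclohexane-1-carboxylate
Product: 12 (1S,3R,4R,5R)-1,3,4-trihydroxy-6-oxabicyclo[3.2.1]octan-7-one (1,5-quinide), via epoxy acid 11 (not isolated)
Conditions: LiOH·H2O (1.1 equiv), THF/H2O, 0 °C; concentrate to dryness; TsOH·H2O (1.3 equiv), MeCN, rt
Reagents that add atoms: lithium hydroxide monohydrate, [Li+].[OH-].O
Why: Saponification, then acid-catalysed intramolecular epoxide opening: Payne migration is impossible because O3 is cis to the oxirane. In the chair with the carboxyl axial, the carboxyl attacks C5 anti to the C5–O bond (trans-diaxial, exo closure to a five-membered lactone). C5 is inverted to the configuration of 21, O4 stays on the O3 face as an axial hydroxyl, and O3 is left equatorial.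

Step 8
Reactants: 13 (E)-caffeic acid
Product: 14 (E)-3-(3,4-diacetoxyphenyl)prop-2-enoic acid
Conditions: Ac2O, pyridine, rt; aqueous HCl work-up
Reagents that add atoms: acetic anhydride, CC(=O)OC(C)=O
Why: Acetylation of both phenols; the aqueous work-up hydrolyses any mixed anhydride at the carboxyl.

Step 9
Reactants: 14 (E)-3-(3,4-diacetoxyphenyl)prop-2-enoic acid
Product: 15 (E)-3-(3,4-diacetoxyphenyl)prop-2-enoyl chloride
Conditions: (COCl)2, DMF (cat.), CH2Cl2, 0 °C → rt; evaporate, use crude
Reagents that add atoms: oxalyl chloride, O=C(Cl)C(=O)Cl
Why: Standard acid chloride formation through the chloroiminium species; aryl acetates and the E-alkene are inert.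

Step 10
Reactants: 12 1,5-quinide; 15 (E)-3-(3,4-diacetoxyphenyl)prop-2-enoyl chloride
Product: 16 3-O-[(E)-3,4-diacetoxycinnamoyl]-1,5-quinide
Conditions: 15 (1.05 equiv), pyridine/CH2Cl2, −20 → 0 °C
Reagents that add atoms: none
Why: Kinetic acylation of the most accessible hydroxyl: O3 is secondary and equatorial, O4 is axial under the lactone bridge and O1 is tertiary next to the lactone carbonyl, so one equivalent of acid chloride at low temperature should go to O3.

Step 11
Reactants: 17 (E)-p-coumaric acid
Product: 18 (E)-3-(4-acetoxyphenyl)prop-2-enoic acid
Conditions: Ac2O, pyridine, rt; aqueous HCl work-up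
Reagents that add atoms: acetic anhydride, CC(=O)OC(C)=O
Why: Phenol acetylation, as in step 8.

Step 12
Reactants: 18 (E)-3-(4-acetoxyphenyl)prop-2-enoic acid
Product: 19 (E)-3-(4-acetoxyphenyl)prop-2-enoyl chloride
Conditions: (COCl)2, DMF (cat.), CH2Cl2, 0 °C → rt; evaporate, use crude
Reagents that add atoms: oxalyl chloride, O=C(Cl)C(=O)Cl
Why: Acid chloride formation, as in step 9.

Step 13
Reactants: 16 3-O-[(E)-3,4-diacetoxycinnamoyl]-1,5-quinide; 19 (E)-3-(4-acetoxyphenyl)prop-2-enoyl chloride
Product: 20 3-O-[(E)-3,4-diacetoxycinnamoyl]-4-O-[(E)-4-acetoxycinnamoyl]-1,5-quinide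
Conditions: 19 (1.5 equiv), DMAP (0.2 equiv), pyridine/CH2Cl2, 0 °C → rt
Reagents that add atoms: none
Why: DMAP-catalysed acylation of the remaining secondary (axial) hydroxyl; the tertiary O1 reacts only under more forcing conditions, and excess acid chloride lets acylation of O4 outrun migration of the O3 ester.

Step 14
Reactants: 20 3-O-[(E)-3,4-diacetoxycinnamoyl]-4-O-[(E)-4-acetoxycinnamoyl]-1,5-quinide
Product: 21 (1R,3R,4S,5R)-3-[(E)-caffeoyloxy]-4-[(E)-p-coumaroyloxy]-1,5-dihydroxycyclohexane-1-carboxylic acid (3-O-caffeoyl-4-O-p-coumaroylquinic acid)
Conditions: 2 M HCl (aq)/THF 1:3, rt, argon, dark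
Reagents that add atoms: water, O
Why: Acid hydrolysis: aryl acetates and the strained bicyclic γ-lactone are cleaved by water in large excess much faster than alkyl cinnamates, and acyl migration, which is fast in base, is slow in acid. No stereocentre is touched, since the lactone opens at the acyl carbon.

## Compound list

1 | diethyl oxalate | CCOC(=O)C(=O)OCC | starting material
2 | allylmagnesium bromide | C=CC[Mg]Br | starting material
3 | ethyl 2-oxopent-4-enoate | C=CCC(=O)C(=O)OCC | intermediate
4 | methyl vinyl ketone | CC(=O)C=C | starting material
5 | 2-(trimethylsilyloxy)buta-1,3-diene | C=CC(=C)O[Si](C)(C)C | intermediate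
6 | ethyl (2R)-4-oxo-2-(prop-2-en-1-yl)-2-(trimethylsilyloxy)hex-5-enoate | C=CC[C@](O[Si](C)(C)C)(C(=O)OCC)CC(=O)C=C | intermediate
7 | ethyl (2R)-2-hydroxy-4-oxo-2-(prop-2-en-1-yl)hex-5-enoate | C=CC[C@](O)(C(=O)OCC)CC(=O)C=C | intermediate
8 | ethyl (2R,4R)-2,4-dihydroxy-2-(prop-2-en-1-yl)hex-5-enoate | C=CC[C@](O)(C(=O)OCC)C[C@@H](O)C=C | intermediate
9 | ethyl (1R,3R)-1,3-dihydroxycyclohex-4-ene-1-carboxylate | CCOC(=O)[C@]1(O)C[C@@H](O)C=CC1 | intermediate
10 | ethyl (1S,3R,4R,5S)-4,5-epoxy-1,3-dihydroxycyclohexane-1-carboxylate | CCOC(=O)[C@]1(O)C[C@@H](O)[C@H]2O[C@H]2C1 | intermediate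
11 | (1S,3R,4R,5S)-4,5-epoxy-1,3-dihydroxycyclohexane-1-carboxylic acid | OC(=O)[C@]1(O)C[C@@H](O)[C@H]2O[C@H]2C1 | intermediate
12 | (1S,3R,4R,5R)-1,3,4-trihydroxy-6-oxabicyclo[3.2.1]octan-7-one (1,5-quinide) | O=C1O[C@@H]2C[C@@]1(O)C[C@@H](O)[C@H]2O | intermediate
13 | (E)-caffeic acid | OC(=O)/C=C/c1ccc(O)c(O)c1 | starting material
14 | (E)-3-(3,4-diacetoxyphenyl)prop-2-enoic acid | CC(=O)Oc1ccc(/C=C/C(=O)O)cc1OC(C)=O | intermediate
15 | (E)-3-(3,4-diacetoxyphenyl)prop-2-enoyl chloride | CC(=O)Oc1ccc(/C=C/C(=O)Cl)cc1OC(C)=O | intermediate
16 | 3-O-[(E)-3,4-diacetoxycinnamoyl]-1,5-quinide | O=C1O[C@@H]2C[C@@]1(O)C[C@@H](OC(=O)/C=C/c1ccc(OC(C)=O)c(OC(C)=O)c1)[C@H]2O | intermediate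
17 | (E)-p-coumaric acid | OC(=O)/C=C/c1ccc(O)cc1 | starting material
18 | (E)-3-(4-acetoxyphenyl)prop-2-enoic acid | CC(=O)Oc1ccc(/C=C/C(=O)O)cc1 | intermediate
19 | (E)-3-(4-acetoxyphenyl)prop-2-enoyl chloride | CC(=O)Oc1ccc(/C=C/C(=O)Cl)cc1 | intermediate
20 | 3-O-[(E)-3,4-diacetoxycinnamoyl]-4-O-[(E)-4-acetoxycinnamoyl]-1,5-quinide | O=C1O[C@@H]2C[C@@]1(O)C[C@@H](OC(=O)/C=C/c1ccc(OC(C)=O)c(OC(C)=O)c1)[C@H]2OC(=O)/C=C/c1ccc(OC(C)=O)cc1 | intermediate
21 | 3-O-caffeoyl-4-O-p-coumaroylquinic acid, (1R,3R,4S,5R) | O=C(/C=C/c1ccc(O)cc1)O[C@H]1[C@H](O)C[C@](O)(C(=O)O)C[C@H]1OC(=O)/C=C/c1ccc(O)c(O)c1 | target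

## Step count and least certain steps

Total: 14 steps. Longest linear sequence: 9 steps (1, 3, 4, 5, 6, 7, 10, 13, 14). Steps 2, 8, 9, 11 and 12 are side branches.

Step 5 (key step). Ruthenium hydride species from catalyst decay may isomerize the free allylic alcohol of 8 to an ethyl ketone or move the allyl double bond. Diol 8 may also close to a butyrolactone whose two alkenes sit on opposite faces and cannot meet. Fallback: from 8, the secondary hydroxyl is silylated (Et3SiCl, imidazole, CH2Cl2, 0 °C) to ethyl (2R,4R)-2-hydroxy-2-(prop-2-en-1-yl)-4-(triethylsilyloxy)hex-5-enoate F1, which can neither lactonize nor undergo redox isomerization. Metathesis with the same catalyst should give ethyl (1R,3R)-1-hydroxy-3-(triethylsilyloxy)cyclohex-4-ene-1-carboxylate F2, and AcOH/THF/H2O removes the silyl group. The route is rejoined at 9.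

Step 3. The terminal alkene of 3 may migrate into conjugation under the Lewis acid. The enolsilane 5 is a weaker nucleophile than a silylketene acetal, so conversion or enantioselectivity may fall. The copper aldolate may also close onto the enone to a tetrahydropyranone. Fallback: from 3, the same catalyst is used with 1-(ethylthio)-1-(trimethylsilyloxy)ethene, the best-precedented nucleophile class. This gives the silyl ether ethyl (2R)-4-(ethylsulfanyl)-4-oxo-2-(prop-2-en-1-yl)-2-(trimethylsilyloxy)butanoate F3 and, after dilute acid, ethyl (2R)-4-(ethylsulfanyl)-2-hydroxy-4-oxo-2-(prop-2-en-1-yl)butanoate F4. A thioester–stannane ketone synthesis then installs the vinyl ketone under neutral conditions: tributyl(vinyl)stannane, Pd2(dba)3 (zerovalent palladium), tri(2-furyl)phosphine, Cu(O2PPh2) (monovalent copper), THF, rt. The route is rejoined at 7.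

Step 4. Hydride may add in conjugate fashion to the vinyl ketone. Syn/anti discrimination may be eroded, because the carbinol carbon is fully substituted and its allyl and ester groups differ little in size. The γ-hydroxy ester may lactonize on work-up. Fallback: from 7, the ring is closed first by the same metathesis to ethyl (1R)-1-hydroxy-3-oxocyclohex-4-ene-1-carboxylate F5, so the same C4=C5 bond is formed one step earlier. Et2BOMe/NaBH4 at −78 °C is then applied to the cyclic ketone. In the ring, boron bridges O1 and the ketone oxygen on one face and hydride can only enter from the other, so only the cis-diol can form, and no open-chain γ-hydroxy ester ever exists. The route is rejoined at 9, passing over 8. F5 can lose water and aromatize, so it would be reduced without storage.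

Step 7. Hydroxide or water may open the oxirane in competition with the carboxyl; attack at C4 would give the wrong diastereomer. Fallback: from 9, the ester is saponified first (LiOH, THF/H2O; then 1 M HCl to pH 2–3, continuous extraction) to (1R,3R)-1,3-dihydroxycyclohex-4-ene-1-carboxylic acid F6. This acid is epoxidized with mCPBA in EtOAc, so that 11 forms under non-aqueous, weakly acidic conditions and closes in the same flask. The route is rejoined at 12, passing over 10.

Step 10. Discrimination between the equatorial O3 and the axial O4 may be insufficient, and some double acylation may occur. Fallback: from 12, Bu2SnO in toluene at reflux with removal of water gives 3,4-O-dibutylstannylene-1,5-quinide F7. Addition of 15 at 0 °C acylates the equatorial oxygen of the cis-diol stannylene, and aqueous work-up rejoins the route at 16.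

Step 14. During the long acid treatment the coumaroyl group may migrate from O4 to the freed O5, a cinnamate may be partly lost, or the lactone may open incompletely. Fallback: from 20, the three aryl acetates are removed first under near-neutral conditions (NH4OAc, aqueous MeOH, rt) to 3-O-caffeoyl-4-O-p-coumaroyl-1,5-quinide F8. The lactone alone is then opened by a short, monitored exposure to 1 M HCl/THF at rt, with unopened lactone recycled. This arrives at 21.

## Further compounds

F1 | step 5 | ethyl (2R,4R)-2-hydroxy-2-(prop-2-en-1-yl)-4-(triethylsilyloxy)hex-5-enoate | C=CC[C@](O)(C(=O)OCC)C[C@@H](O[Si](CC)(CC)CC)C=C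
F2 | step 5 | ethyl (1R,3R)-1-hydroxy-3-(triethylsilyloxy)cyclohex-4-ene-1-carboxylate | CCOC(=O)[C@]1(O)C[C@@H](O[Si](CC)(CC)CC)C=CC1
F3 | step 3 | ethyl (2R)-4-(ethylsulfanyl)-4-oxo-2-(prop-2-en-1-yl)-2-(trimethylsilyloxy)butanoate | C=CC[C@](O[Si](C)(C)C)(C(=O)OCC)CC(=O)SCC
F4 | step 3 | ethyl (2R)-4-(ethylsulfanyl)-2-hydroxy-4-oxo-2-(prop-2-en-1-yl)butanoate | C=CC[C@](O)(C(=O)OCC)CC(=O)SCC
F5 | step 4 | ethyl (1R)-1-hydroxy-3-oxocyclohex-4-ene-1-carboxylate | CCOC(=O)[C@]1(O)CC(=O)C=CC1
F6 | step 7 | (1R,3R)-1,3-dihydroxycyclohex-4-ene-1-carboxylic acid | OC(=O)[C@]1(O)C[C@@H](O)C=CC1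
F7 | step 10 | 3,4-O-dibutylstannylene-1,5-quinide | O=C1O[C@@H]2C[C@@]1(O)C[C@@H](O[Sn](CCCC)(CCCC)O3)[C@H]23
F8 | step 14 | 3-O-caffeoyl-4-O-p-coumaroyl-1,5-quinide | O=C1O[C@@H]2C[C@@]1(O)C[C@@H](OC(=O)/C=C/c1ccc(O)c(O)c1)[C@H]2OC(=O)/C=C/c1ccc(O)cc1
A1 | alternative 1 | methyl 1,2-epoxy-5-O-(tert-butyldimethylsilyl)shikimate (oxirane cis to O3) | COC(=O)[C@@]12C[C@@H](O[Si](C)(C)C(C)(C)C)[C@H](O)[C@H](O)[C@@H]1O2
A2 | alternative 1 | (−)-shikimic acid | OC(=O)C1=C[C@@H](O)[C@@H](O)[C@H](O)C1
A3 | alternative 2 | 5-hydroxy-3,4-O-isopropylidene-1-methylenecyclohexane-3,4-diol (O5 trans to O4) | C=C1C[C@@H](O)[C@@H]2OC(C)(C)O[C@@H]2C1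
A4 | alternative 2 | 2-deoxy-L-ribose (open-chain form) | O=CC[C@@H](O)[C@@H](O)CO
A5 | alternative 3 | spiro cyclohexene dioxolanone (Diels–Alder adduct) | O=C1O[C@H](C(C)(C)C)O[C@@]12CC=CCC2
A6 | alternative 3 | (2R)-2-tert-butyl-5-methylene-1,3-dioxolan-4-one | O=C1O[C@H](C(C)(C)C)OC1=C
A7 | alternative 3 | buta-1,3-diene | C=CC=C
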